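**Assumption:** the SMILES is read as (1R,2R,4E,8S,9S,10R) in bicyclo numbering. In the text the carbocycle is numbered C1 (CH–O-angeloyl), C2, C3=C4(CH3), C5, C6, C7 (isopropyl), C8 (OAc), C9 and C10 (oxirane, CH3 on C10). The facial senses of (R)- and (S)-TRIP (3,3′-bis(2,4,6-triisopropylphenyl)-1,1′-binaphthyl-2,2′-diyl hydrogen phosphate) are taken by analogy with their reported behaviour in allylborations.

## Retrosynthetic overview

1. The target comes from macrocyclic epoxy alcohol 19 by angeloylation at C1 (ring A = ten-membered carbocycle, ring B = oxirane).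
2. Key disconnection C4–C5: nickel-mediated radical coupling of the primary alkyl iodide with the E-iodoalkene of acyclic epoxy diiodide 18. Ring B is made first (hydroxyl-directed epoxidation of 17), ring A last.
3. Diiodide 17 comes from enyne 13 by one double hydrozirconation–iodination.
4. Enyne 13 is built on 3-methylbut-2-enal by two catalyst-controlled boron additions: Z-γ-isopropylallylboration (C7–C8), SeO2 oxidation of the E-methyl group to the C1 aldehyde, then 1-methylallenylboration (C1–C2).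
5. Starting materials: 4-methylpenta-1,3-diene, 3-methylbut-2-enal, but-2-yn-1-ol, angelic acid.

## Route

Step 1
Reactants: 1 4-methylpenta-1,3-diene
Product: 2 4,4,5,5-tetramethyl-2-[(2Z)-4-methylpent-2-en-1-yl]-1,3,2-dioxaborolane
Conditions: pinacolborane (1.05 equiv), Ni(cod)2 (2.5 mol %), PCy3 (2.5 mol %), toluene, 25 °C
Reagents that add atoms: pinacolborane, [H]B1OC(C)(C)C(C)(C)O1
Why: Nickel-catalysed 1,4-hydroboration of a 1,3-diene puts hydride on C4 and boron on C1 of the s-cis-bound diene through a nickel allyl, which fixes the Z geometry that later becomes the syn C7/C8 relationship.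

Step 2
Reactants: 2 4,4,5,5-tetramethyl-2-[(2Z)-4-methylpent-2-en-1-yl]-1,3,2-dioxaborolane; 3 3-methylbut-2-enal
Product: 5 (3R,4S)-6-methyl-3-(propan-2-yl)hepta-1,5-dien-4-ol, via pinacol borate ester 4 (not isolated)
Conditions: (S)-TRIP (5 mol %), 4 Å MS, toluene, −30 °C; then aq. NaHCO3
Reagents that add atoms: none
Why: Chiral-phosphoric-acid-catalysed allylboration through a closed Zimmerman–Traxler chair places the Z-configured γ-isopropyl group axial so that C7 and C8 form syn, and the (S)-acid, the antipode of the acid that sends allylboronates to the Re face of conjugated aldehydes, exposes the Si face to give the (3R,4S) alcohol.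

Step 3
Reactants: 5 (3R,4S)-6-methyl-3-(propan-2-yl)hepta-1,5-dien-4-ol
Product: 6 (3R,4S)-6-methyl-3-(propan-2-yl)hepta-1,5-dien-4-yl acetate
Conditions: Ac2O, pyridine, DMAP (cat.), CH2Cl2, 0 → 25 °C
Reagents that add atoms: acetic anhydride, CC(=O)OC(C)=O
Why: DMAP-catalysed acylation of a secondary alcohol installs the C8 acetate of the target directly and touches no stereocentre.

Step 4
Reactants: 6 (3R,4S)-6-methyl-3-(propan-2-yl)hepta-1,5-dien-4-yl acetate
Product: 8 (2E,4S,5R)-2-methyl-1-oxo-5-(propan-2-yl)hepta-2,6-dien-4-yl acetate, via allylic alcohol 7 (not isolated)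
Conditions: SeO2 (1.5 equiv), 1,4-dioxane, 80 °C
Reagents that add atoms: selenium dioxide, O=[Se]=O
Why: Riley allylic oxidation (ene reaction then 2,3-sigmatropic shift) attacks the trisubstituted alkene only at its E-methyl group, giving the E-enal that carries C1 at the aldehyde level while the monosubstituted alkene and the acetate stay intact.

Step 5
Reactants: 9 but-2-yn-1-ol
Product: 10 but-2-yn-1-yl methyl carbonate
Conditions: ClCO2Me, pyridine, CH2Cl2, 0 °C
Reagents that add atoms: methyl chloroformate, COC(Cl)=O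
Why: O-acylation of a primary propargylic alcohol with a chloroformate gives the carbonate leaving group needed for the SN2′ borylation.

Step 6
Reactants: 10 but-2-yn-1-yl methyl carbonate
Product: 11 2-(buta-2,3-dien-2-yl)-4,4,5,5-tetramethyl-1,3,2-dioxaborolane
Conditions: B2pin2 (1.1 equiv), CuCl (5 mol %), KOtBu (5 mol %), Xantphos (5 mol %), THF, 25 °C
Reagents that add atoms: bis(pinacolato)diboron, CC1(C)OB(OC1(C)C)B1OC(C)(C)C(C)(C)O1
Why: Copper-catalysed SN2′ borylation of a propargylic carbonate delivers boron to the alkyne carbon remote from the leaving group and gives the 1-methylallenylboronate regiospecifically, the expelled methoxide regenerating the copper alkoxide.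

Step 7
Reactants: 8 (2E,4S,5R)-2-methyl-1-oxo-5-(propan-2-yl)hepta-2,6-dien-4-yl acetate; 11 2-(buta-2,3-dien-2-yl)-4,4,5,5-tetramethyl-1,3,2-dioxaborolane
Product: 13 (3R,4S,5E,7R)-7-hydroxy-6-methyl-3-(propan-2-yl)undeca-1,5-dien-9-yn-4-yl acetate, via pinacol borate ester 12 (not isolated)
Conditions: (R)-TRIP (10 mol %), 4 Å MS, toluene, 0 °C; then aq. NaHCO3
Reagents that add atoms: none
Why: Chiral-phosphoric-acid-catalysed propargylboration (SE2′ through a six-membered cyclic transition state) joins C1 to C2 and leaves the methyl-capped alkyne, the (R)-acid sending the allenylboronate to the Re face of the enal so that C1 is set as R under catalyst control because the C7/C8 stereocentres are remote.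

Step 8
Reactants: 13 (3R,4S,5E,7R)-7-hydroxy-6-methyl-3-(propan-2-yl)undeca-1,5-dien-9-yn-4-yl acetate
Product: 17 (2E,5R,6E,8S,9S)-5-hydroxy-2,11-diiodo-6-methyl-9-(propan-2-yl)undeca-2,6-dien-8-yl acetate, via trimethylsilyl ether 14 (not isolated), via bis-zirconocene 15 (not isolated), via silylated diiodide 16 (not isolated)
Conditions: (Me3Si)2NH, TMSOTf (cat.), CH2Cl2, 25 °C, evaporate; Cp2Zr(H)Cl (3.5 equiv), CH2Cl2, 25 °C, 3 h; I2, 0 °C; citric acid, MeOH, 0 °C
Reagents that add atoms: iodine, II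
Why: Hydrozirconation–iodination adds Zr–H syn, placing zirconium on the terminal carbon of the monosubstituted alkene and, after equilibration with excess reagent, on the methyl-bearing alkyne carbon (the silyl ether prevents alkoxide-directed reversal), and iodinolysis with retention gives the primary iodide and the E-iodoalkene in one operation.

Step 9
Reactants: 17 (2E,5R,6E,8S,9S)-5-hydroxy-2,11-diiodo-6-methyl-9-(propan-2-yl)undeca-2,6-dien-8-yl acetate
Product: 18 (1S,2S)-1-{(2R,3R)-3-[(1R,3E)-1-hydroxy-4-iodopent-3-en-1-yl]-3-methyloxiran-2-yl}-4-iodo-2-(propan-2-yl)butyl acetate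
Conditions: VO(acac)2 (5 mol %), t-BuOOH (1.5 equiv, decane), CH2Cl2, 0 °C
Reagents that add atoms: tert-butyl hydroperoxide, CC(C)(C)OO
Why: Vanadium-catalysed hydroxyl-directed epoxidation delivers oxygen syn to the C1 hydroxyl through the conformer that keeps C2 away from the C10 methyl group (A(1,2) strain), giving the erythro epoxy alcohol with the 9R,10R oxirane on the face that the C8 stereocentre also favours sterically, while the electron-poor iodoalkene is left alone.

Step 10
Reactants: 18 (1S,2S)-1-{(2R,3R)-3-[(1R,3E)-1-hydroxy-4-iodopent-3-en-1-yl]-3-methyloxiran-2-yl}-4-iodo-2-(propan-2-yl)butyl acetate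
Product: 19 (1R,2R,4E,8S,9S,10R)-2-hydroxy-1,5-dimethyl-8-(propan-2-yl)-11-oxabicyclo[8.1.0]undec-4-en-9-yl acetate
Conditions: NiBr2(dme) (30 mol %), 4,4′-di-tert-butyl-2,2′-bipyridine (33 mol %), Mn powder (4 equiv), DMA, 25 °C, 18 added over 12 h to 2 mM
Reagents that add atoms: none
Why: Proposed new method: the alkenyl iodide adds oxidatively to zerovalent nickel with retention of the E geometry, monovalent nickel turns the primary iodide into the C5 radical, and capture of this radical by the tethered alkenylnickel followed by reductive elimination from trivalent nickel closes the ten-membered ring at C4–C5; the closest known reaction is the intermolecular nickel-catalysed reductive cross-electrophile coupling of alkenyl halides with alkyl iodides, and the oxirane installed beforehand removes both the C9=C10 alkene that would trap the C5 radical by 5-exo cyclisation and the allylic acetate that nickel could ionise.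

Step 11
Reactants: 19 (1R,2R,4E,8S,9S,10R)-2-hydroxy-1,5-dimethyl-8-(propan-2-yl)-11-oxabicyclo[8.1.0]undec-4-en-9-yl acetate; 20 angelic acid
Product: 22 (1R,2R,4E,8S,9S,10R)-9-(acetyloxy)-1,5-dimethyl-8-(propan-2-yl)-11-oxabicyclo[8.1.0]undec-4-en-2-yl (2Z)-2-methylbut-2-enoate, via mixed anhydride 21 (not isolated)
Conditions: 20, 2,4,6-trichlorobenzoyl chloride, Et3N, THF, 25 °C, filter; then 19, toluene, 80 °C
Reagents that add atoms: none
Why: Yamaguchi-type mixed-anhydride esterification without a nucleophilic catalyst acylates the hindered C1 hydroxyl with retention and avoids the conjugate-addition pathway that isomerises angelates to tiglates.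

## Compound list

1 | 4-methylpenta-1,3-diene | C=CC=C(C)C | starting material
2 | 4,4,5,5-tetramethyl-2-[(2Z)-4-methylpent-2-en-1-yl]-1,3,2-dioxaborolane | CC(C)/C=C\CB1OC(C)(C)C(C)(C)O1 | intermediate
3 | 3-methylbut-2-enal | CC(C)=CC=O | starting material
4 | pinacol borate ester of 5 (O–B(pin) in place of O–H) | C=C[C@@H](C(C)C)[C@H](OB1OC(C)(C)C(C)(C)O1)C=C(C)C | intermediate
5 | (3R,4S)-6-methyl-3-(propan-2-yl)hepta-1,5-dien-4-ol | C=C[C@@H](C(C)C)[C@H](O)C=C(C)C | intermediate
6 | (3R,4S)-6-methyl-3-(propan-2-yl)hepta-1,5-dien-4-yl acetate | C=C[C@@H](C(C)C)[C@H](OC(C)=O)C=C(C)C | intermediate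
7 | (2E,4S,5R)-1-hydroxy-2-methyl-5-(propan-2-yl)hepta-2,6-dien-4-yl acetate | C=C[C@@H](C(C)C)[C@H](OC(C)=O)/C=C(\C)CO | intermediate
8 | (2E,4S,5R)-2-methyl-1-oxo-5-(propan-2-yl)hepta-2,6-dien-4-yl acetate | C=C[C@@H](C(C)C)[C@H](OC(C)=O)/C=C(\C)C=O | intermediate
9 | but-2-yn-1-ol | CC#CCO | starting material
10 | but-2-yn-1-yl methyl carbonate | CC#CCOC(=O)OC | intermediate
11 | 2-(buta-2,3-dien-2-yl)-4,4,5,5-tetramethyl-1,3,2-dioxaborolane | C=C=C(C)B1OC(C)(C)C(C)(C)O1 | intermediate
12 | pinacol borate ester of 13 (O–B(pin) at C1) | C=C[C@@H](C(C)C)[C@H](OC(C)=O)/C=C(\C)[C@H](OB1OC(C)(C)C(C)(C)O1)CC#CC | intermediate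
13 | (3R,4S,5E,7R)-7-hydroxy-6-methyl-3-(propan-2-yl)undeca-1,5-dien-9-yn-4-yl acetate | C=C[C@@H](C(C)C)[C@H](OC(C)=O)/C=C(\C)[C@H](O)CC#CC | intermediate
14 | (3R,4S,5E,7R)-6-methyl-3-(propan-2-yl)-7-[(trimethylsilyl)oxy]undeca-1,5-dien-9-yn-4-yl acetate | C=C[C@@H](C(C)C)[C@H](OC(C)=O)/C=C(\C)[C@H](O[Si](C)(C)C)CC#CC | intermediate
15 | bis-zirconocene: 16 with Cp2Zr(Cl) in place of each iodine (alkyl–Zr at C5, E-alkenyl–Zr at C4) | Cl[Zr](CC[C@@H](C(C)C)[C@H](OC(C)=O)/C=C(\C)[C@H](O[Si](C)(C)C)C/C=C(\C)[Zr](Cl)(C1C=CC=C1)C1C=CC=C1)(C1C=CC=C1)C1C=CC=C1 | intermediate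
16 | (2E,5R,6E,8S,9S)-2,11-diiodo-6-methyl-9-(propan-2-yl)-5-[(trimethylsilyl)oxy]undeca-2,6-dien-8-yl acetate | ICC[C@@H](C(C)C)[C@H](OC(C)=O)/C=C(\C)[C@H](O[Si](C)(C)C)C/C=C(\C)I | intermediate
17 | (2E,5R,6E,8S,9S)-5-hydroxy-2,11-diiodo-6-methyl-9-(propan-2-yl)undeca-2,6-dien-8-yl acetate | ICC[C@@H](C(C)C)[C@H](OC(C)=O)/C=C(\C)[C@H](O)C/C=C(\C)I | intermediate
18 | (1S,2S)-1-{(2R,3R)-3-[(1R,3E)-1-hydroxy-4-iodopent-3-en-1-yl]-3-methyloxiran-2-yl}-4-iodo-2-(propan-2-yl)butyl acetate | ICC[C@@H](C(C)C)[C@H](OC(C)=O)[C@H]1O[C@@]1([C@H](O)C/C=C(\C)I)C | intermediate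
19 | (1R,2R,4E,8S,9S,10R)-2-hydroxy-1,5-dimethyl-8-(propan-2-yl)-11-oxabicyclo[8.1.0]undec-4-en-9-yl acetate | O[C@@H]1C/C=C(\C)CC[C@@H](C(C)C)[C@H](OC(C)=O)[C@H]2O[C@@]21C | intermediate
20 | angelic acid, (2Z)-2-methylbut-2-enoic acid | C/C=C(/C)C(=O)O | starting material
21 | (2Z)-2-methylbut-2-enoic 2,4,6-trichlorobenzoic anhydride | C/C=C(/C)C(=O)OC(=O)c1c(Cl)cc(Cl)cc1Cl | intermediate
22 | (1R,2R,4E,8S,9S,10R)-9-(acetyloxy)-1,5-dimethyl-8-(propan-2-yl)-11-oxabicyclo[8.1.0]undec-4-en-2-yl (2Z)-2-methylbut-2-enoate | C/C=C(/C)C(=O)O[C@@H]1C/C=C(\C)CC[C@@H](C(C)C)[C@H](OC(C)=O)[C@H]2O[C@@]21C | target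

## Step count

Total step count: 11.
Longest linear sequence: 9 steps (steps 1–4 and 7–11, from 1).

## Steps most likely to fail

**Step 10 (nickel radical macrocyclisation).** It is unprecedented at this ring size. Likely failures are reduction of the C5 radical, intermolecular coupling, and opening of the epoxy alcohol by nickel or by the manganese iodide formed.

Fallback: set out from 18 and close the same bond by a polar palladium coupling. Silylation ((Me3Si)2NH, cat. TMSOTf) gives the trimethylsilyl ether of 18 F1. Zinc insertion into the primary C–I bond only (Zn dust, LiCl, THF, 25 °C, at which the iodoalkene is inert) gives the alkylzinc iodide F2. Intramolecular Negishi coupling (Pd(PPh3)4, THF, 50 °C, 2 mM) gives the trimethylsilyl ether of 19 F3. Citric acid in MeOH removes the silyl group, and the route is rejoined at 19.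

**Step 8 (double hydrozirconation–iodination).** The acetate is exposed to excess Cp2Zr(H)Cl for hours, and the alkyne regiochemistry depends on equilibration.

Fallback: set out from 13 and dispense with the alkyl iodide. After silylation to 14, Cp2Zr(H)Cl (1.5 equiv, 25 °C, 1 h) hydrozirconates only the alkyne to the alkenylzirconocene F4. Iodinolysis gives the silylated iodoalkene F5, and citric acid/MeOH gives the iodoalkene alcohol F6 with the terminal alkene intact. VO(acac)2/t-BuOOH, as in step 9, gives the epoxy alcohol F7. 9-BBN (2.2 equiv, THF) hydroborates the terminal alkene and caps the hydroxyl, giving the bis-borane F8. Intramolecular B-alkyl Suzuki–Miyaura coupling (Pd(dppf)Cl2, AsPh3, K3PO4, DMF/H2O, 25 °C, 2 mM) closes C4–C5 and rejoins the route at 19.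

**Step 7 (asymmetric propargylboration).** The 1-methyl-substituted allenylboronate and the α-branched γ-acetoxy enal are both untested partners for the chiral acid.

Fallback: set out from 8 and set C1 by reduction instead. Uncatalysed addition of 11 (toluene, 40 °C) gives the C1-epimeric borate esters F9 and, after hydrolysis, the C1-epimeric homopropargylic alcohols F10. Dess–Martin periodinane (NaHCO3 buffer, 0 °C, to limit isomerisation to the allenyl ketone) gives the enone F11. Reduction with (S)-2-methyl-CBS-oxazaborolidine and catecholborane (toluene, −78 °C), the alkenyl group acting as the large substituent, sets C1 as R and rejoins the route at 13.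

## Further compounds

F1 | step 10 | trimethylsilyl ether of 18 | ICC[C@@H](C(C)C)[C@H](OC(C)=O)[C@H]1O[C@@]1([C@H](O[Si](C)(C)C)C/C=C(\C)I)C
F2 | step 10 | alkylzinc iodide from F1 (IZn at C5) | I[Zn]CC[C@@H](C(C)C)[C@H](OC(C)=O)[C@H]1O[C@@]1([C@H](O[Si](C)(C)C)C/C=C(\C)I)C
F3 | step 10 | trimethylsilyl ether of 19 | C[Si](C)(C)O[C@@H]1C/C=C(\C)CC[C@@H](C(C)C)[C@H](OC(C)=O)[C@H]2O[C@@]21C
F4 | step 8 | alkenylzirconocene from 14 (Cp2Zr(Cl) at C4, terminal alkene intact) | C=C[C@@H](C(C)C)[C@H](OC(C)=O)/C=C(\C)[C@H](O[Si](C)(C)C)C/C=C(\C)[Zr](Cl)(C1C=CC=C1)C1C=CC=C1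
F5 | step 8 | silylated iodoalkene (iodine at C4, terminal alkene intact) | C=C[C@@H](C(C)C)[C@H](OC(C)=O)/C=C(\C)[C@H](O[Si](C)(C)C)C/C=C(\C)I
F6 | step 8 | iodoalkene alcohol (17 with CH=CH2 in place of CH2CH2I) | C=C[C@@H](C(C)C)[C@H](OC(C)=O)/C=C(\C)[C@H](O)C/C=C(\C)I
F7 | step 8 | epoxy alcohol (18 with CH=CH2 in place of CH2CH2I) | C=C[C@@H](C(C)C)[C@H](OC(C)=O)[C@H]1O[C@@]1([C@H](O)C/C=C(\C)I)C
F8 | step 8 | bis-borane from F7 (9-BBN on C5 and on the C1 oxygen) | CC(C)[C@H](CCB1C2CCCC1CCC2)[C@H](OC(C)=O)[C@H]1O[C@@]1([C@H](OB1C2CCCC1CCC2)C/C=C(\C)I)C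
F9 | step 7 | C1-epimeric pinacol borate esters (12 and its C1 epimer) | C=C[C@@H](C(C)C)[C@H](OC(C)=O)/C=C(\C)C(OB1OC(C)(C)C(C)(C)O1)CC#CC
F10 | step 7 | C1-epimeric homopropargylic alcohols (13 and its C1 epimer) | C=C[C@@H](C(C)C)[C@H](OC(C)=O)/C=C(\C)C(O)CC#CC
F11 | step 7 | (3R,4S,5E)-6-methyl-7-oxo-3-(propan-2-yl)undeca-1,5-dien-9-yn-4-yl acetate | C=C[C@@H](C(C)C)[C@H](OC(C)=O)/C=C(\C)C(=O)CC#CC
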